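**Retrosynthetic overview**
1. The cyclohexane ring of the target has a quaternary C1 (O-acyl, CO2H) between two CH2 groups (C2, C6). That is the retron of a Diels–Alder reaction of buta-1,3-diene with a 2-oxyacrylate; the key step forms C1–C2 and C5–C6, closes the only carbocycle and sets C1.
2. C3, C4 and C5 are relayed from C1. The C1 oxygen (as a tert-butyl carbonate) is delivered to C3 by iodocarbonate cyclization, which forces O1/O3 cis; loss of HI leaves C4=C5; the C3–OH then directs an epoxidation to the same ring face.
3. The C4–C5 oxirane is the latent trans-diol and the only "protection" of O4/O5, so the two caffeoyl groups go on the only free hydroxyls, O1 and O3.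
4. Last, the C1 ester carbonyl opens the oxirane at C5 (inversion; O5 cis to the carboxyl, O4 cis to O3); hydrolysis of the resulting γ-lactone and the aryl acetates gives the target.
5. Ring order: cyclohexene (Diels–Alder) → transient C1/C3 1,3-dioxan-2-one bridge → C4/C5 oxirane → transient C1/C5 γ-lactone.

Key step: step 3

Assumption: ring atoms are numbered as in quinic acid (C1 quaternary, C3 CH–O-caffeoyl, C4 and C5 CH–OH); the target is the (1R,3R,4S,5R) isomer with O1, O3, O4 on one ring face and CO2H, O5 on the other. Phenols are carried as acetates. Common reagents are not numbered.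

**Route**

Step 1
Reactants: 1 (S)-lactic acid; 2 pivalaldehyde
Product: 3 (2S,5S)-2-tert-butyl-5-methyl-1,3-dioxolan-4-one
Conditions: cat. TsOH, cat. H2SO4, pentane, reflux, Dean–Stark; crystallization from pentane, −78 °C
Reagents that add atoms: none
Why: Acid-catalysed acetalization of an α-hydroxy acid under water removal (self-regeneration-of-stereocentres principle); the lactate centre should favour the cis acetal, which fixes the new acetal centre C2 as S and should be enriched by crystallization.

Step 2
Reactants: 3 (2S,5S)-2-tert-butyl-5-methyl-1,3-dioxolan-4-one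
Product: 5 (2S)-2-tert-butyl-5-methylidene-1,3-dioxolan-4-one, via 5-bromodioxolanone 4 (not isolated)
Conditions: NBS, cat. AIBN, PhCF3, reflux; filter; then Et3N, Et2O, 0 °C → rt
Reagents that add atoms: none
Why: Wohl–Ziegler radical bromination at the captodative C5–H followed by E2 loss of HBr into the methyl group should give the exocyclic alkene, leaving the acetal carbon C2 as the only stereocentre.

Step 3
Reactants: 5 (2S)-2-tert-butyl-5-methylidene-1,3-dioxolan-4-one; 6 buta-1,3-diene
Product: 7 (2S,5R)-2-tert-butyl-1,3-dioxaspiro[4.5]dec-7-en-4-one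
Conditions: 6 (excess), cat. BHT, toluene, sealed tube, 90–100 °C
Reagents that add atoms: none
Why: Concerted thermal [4π+2π] cycloaddition of s-cis butadiene to the exocyclic C=C of the captodative 2-oxyacrylate 5; the closest known reaction type is the auxiliary-controlled Diels–Alder reaction of 5-methylidene-1,3-dioxolan-4-ones with simple dienes. It closes the only carbocycle of the target, the cyclohexene, in intermolecular [4+2] mode by forming C1–C2 and C5–C6 (quinic numbering) around the future quaternary C1. The one new stereocentre, spiro C5 of 7 (C1 of the target), is controlled by the acetal centre C2: the diene should add to the face of the flat dioxolanone anti to the tert-butyl group, so that the allylic ring CH2 ends up anti to tert-butyl. Only π-facial selectivity is needed, because the symmetric diene makes regiochemistry and endo/exo orientation irrelevant to the constitution and configuration of 7. The competing process is radical polymerization of the dienophile, which BHT and excess diene should hold back. The precursor is two steps from lactic acid, whereas the product already holds the ring, the quaternary C–O/C–CO centre and the alkene from which C3, C4 and C5 are relayed.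

Step 4
Reactants: 7 (2S,5R)-2-tert-butyl-1,3-dioxaspiro[4.5]dec-7-en-4-one
Product: 8 methyl (1R)-1-hydroxycyclohex-3-ene-1-carboxylate
Conditions: cat. NaOMe, MeOH, 0 °C → rt
Reagents that add atoms: methanol CO
Why: Methoxide transesterification opens the dioxolanone and the hemiacetal alkoxide collapses with loss of pivalaldehyde; the quaternary C1 has no α-hydrogen and cannot epimerize.

Step 5
Reactants: 8 methyl (1R)-1-hydroxycyclohex-3-ene-1-carboxylate
Product: 10 methyl (1R)-1-[(tert-butoxycarbonyl)oxy]cyclohex-3-ene-1-carboxylate, via lithium alkoxide 9 (not isolated)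
Conditions: LiHMDS, THF, −78 °C; then Boc2O, −78 → 0 °C
Reagents that add atoms: di-tert-butyl dicarbonate CC(C)(C)OC(=O)OC(=O)OC(C)(C)C
Why: O-acylation of the tertiary lithium alkoxide of an α-hydroxy ester with Boc2O should give the homoallylic tert-butyl carbonate without touching C1.

Step 6
Reactants: 10 methyl (1R)-1-[(tert-butoxycarbonyl)oxy]cyclohex-3-ene-1-carboxylate
Product: 11 methyl (1R,5R,6R)-6-iodo-3-oxo-2,4-dioxabicyclo[3.3.1]nonane-1-carboxylate
Conditions: IBr, toluene, −80 °C; aq. Na2S2O3/NaHCO3 quench
Reagents that add atoms: iodine monobromide IBr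
Why: Iodocarbonate cyclization of a homoallylic tert-butyl carbonate: the iodonium ion forms reversibly, the axial carbonate carbonyl oxygen opens it at C3 (six-membered ring, trans-diaxial) and loss of the tert-butyl group as t-BuBr makes this irreversible, so the bridge forces the new C3–O cis to C1–O and places C4–I trans to it.

Step 7
Reactants: 11 methyl (1R,5R,6R)-6-iodo-3-oxo-2,4-dioxabicyclo[3.3.1]nonane-1-carboxylate
Product: 13 methyl (1R,3R)-1,3-dihydroxycyclohex-4-ene-1-carboxylate, via bicyclic alkene carbonate 12 (not isolated)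
Conditions: DBU, toluene, 80 °C; then MeOH, cat. K2CO3, rt
Reagents that add atoms: none
Why: Anti-periplanar E2 elimination can only use the axial C5–H (the C3–H is equatorial), which should give the C4=C5 alkene, and base-catalysed methanolysis of the cyclic carbonate then frees the cis-1,3-diol without touching a stereocentre.

Step 8
Reactants: 13 methyl (1R,3R)-1,3-dihydroxycyclohex-4-ene-1-carboxylate
Product: 14 methyl (1R,2R,4S,6S)-2,4-dihydroxy-7-oxabicyclo[4.1.0]heptane-4-carboxylate (oxirane cis to both hydroxyls, trans to CO2Me)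
Conditions: cat. VO(acac)2, t-BuOOH (decane), CH2Cl2, 0 °C → rt
Reagents that add atoms: tert-butyl hydroperoxide CC(C)(C)OO
Why: Vanadium-catalysed hydroxyl-directed epoxidation: the allylic C3–OH (supported by the homoallylic C1–OH on the same face) should deliver oxygen to the alkene face cis to both hydroxyls, setting C4 and C5 of the oxirane.

Step 9
Reactants: 15 caffeic acid
Product: 16 (E)-3-(3,4-diacetoxyphenyl)prop-2-enoic acid
Conditions: Ac2O, pyridine, cat. DMAP, 0 °C → rt; then H2O/THF
Reagents that add atoms: acetic anhydride CC(=O)OC(C)=O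
Why: Standard acetylation of both phenols; the mixed anhydride at the carboxyl group is hydrolysed on aqueous work-up.

Step 10
Reactants: 16 (E)-3-(3,4-diacetoxyphenyl)prop-2-enoic acid
Product: 17 (E)-3-(3,4-diacetoxyphenyl)prop-2-enoyl chloride
Conditions: (COCl)2, cat. DMF, CH2Cl2, 0 °C → rt; used crude
Reagents that add atoms: oxalyl chloride O=C(Cl)C(Cl)=O
Why: Vilsmeier-type activation converts the acid into the acid chloride, which aryl acetates and the (E)-alkene tolerate.

Step 11
Reactants: 14 methyl (1R,2R,4S,6S)-2,4-dihydroxy-7-oxabicyclo[4.1.0]heptane-4-carboxylate; 17 (E)-3-(3,4-diacetoxyphenyl)prop-2-enoyl chloride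
Product: 18 methyl 1,3-bis-O-(3,4-di-O-acetylcaffeoyl)-4,5-anhydroquinate (the bis-ester of 14, configuration unchanged)
Conditions: 17 (3 equiv), Et3N, DMAP, CH2Cl2, 0 °C → rt
Reagents that add atoms: none
Why: DMAP-catalysed acylation through the N-acylpyridinium ion should esterify the secondary C3–OH and the ester-activated tertiary C1–OH, the only hydroxyls present because O4/O5 are tied up in the oxirane.

Step 12
Reactants: 18 methyl 1,3-bis-O-(3,4-di-O-acetylcaffeoyl)-4,5-anhydroquinate
Product: 20 1,3-di-O-caffeoylquinic acid (target), via bis(diacetylcaffeoyl)quinide 19 (not isolated)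
Conditions: TFA, CH2Cl2, 0 °C → rt; concentrate; then 2 M aq. HCl/THF (1:3), rt
Reagents that add atoms: water O
Why: Neighbouring-group opening of the protonated oxirane by the C1 ester carbonyl oxygen (epoxy ester → hydroxy lactone, 5-exo, trans-diaxial) should invert C5 (O5 cis to the carboxyl), keep C4–O cis to O3 and expel the ester methyl, after which aqueous acid hydrolyses the strained γ-lactone and the four aryl acetates while the cinnamate-type esters should persist.

**Compound list**
1 | (S)-lactic acid | C[C@H](O)C(=O)O | starting material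
2 | pivalaldehyde | CC(C)(C)C=O | starting material
3 | (2S,5S)-2-tert-butyl-5-methyl-1,3-dioxolan-4-one | C[C@@H]1O[C@H](C(C)(C)C)OC1=O | intermediate
4 | (2R,5R)-5-bromo-2-tert-butyl-5-methyl-1,3-dioxolan-4-one (not isolated) | C[C@]1(Br)O[C@H](C(C)(C)C)OC1=O | intermediate
5 | (2S)-2-tert-butyl-5-methylidene-1,3-dioxolan-4-one | C=C1O[C@H](C(C)(C)C)OC1=O | intermediate
6 | buta-1,3-diene | C=CC=C | starting material
7 | (2S,5R)-2-tert-butyl-1,3-dioxaspiro[4.5]dec-7-en-4-one | C1=CC[C@]2(O[C@H](C(C)(C)C)OC2=O)CC1 | intermediate
8 | methyl (1R)-1-hydroxycyclohex-3-ene-1-carboxylate | C1=CC[C@@](O)(C(=O)OC)CC1 | intermediate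
9 | lithium (1R)-1-(methoxycarbonyl)cyclohex-3-en-1-olate (not isolated) | C1=CC[C@@]([O-])(C(=O)OC)CC1.[Li+] | intermediate
10 | methyl (1R)-1-[(tert-butoxycarbonyl)oxy]cyclohex-3-ene-1-carboxylate | C1=CC[C@@](OC(=O)OC(C)(C)C)(C(=O)OC)CC1 | intermediate
11 | methyl (1R,5R,6R)-6-iodo-3-oxo-2,4-dioxabicyclo[3.3.1]nonane-1-carboxylate | O=C1O[C@@H]2C[C@@](O1)(C(=O)OC)CC[C@H]2I | intermediate
12 | methyl (1R,5R)-3-oxo-2,4-dioxabicyclo[3.3.1]non-6-ene-1-carboxylate (not isolated) | O=C1O[C@@H]2C[C@@](O1)(C(=O)OC)CC=C2 | intermediate
13 | methyl (1R,3R)-1,3-dihydroxycyclohex-4-ene-1-carboxylate | O[C@@H]1C[C@@](O)(C(=O)OC)CC=C1 | intermediate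
14 | methyl (1R,2R,4S,6S)-2,4-dihydroxy-7-oxabicyclo[4.1.0]heptane-4-carboxylate | O[C@@H]1C[C@@](O)(C(=O)OC)C[C@@H]2O[C@H]12 | intermediate
15 | caffeic acid | O=C(O)/C=C/c1ccc(O)c(O)c1 | starting material
16 | (E)-3-(3,4-diacetoxyphenyl)prop-2-enoic acid | CC(=O)Oc1ccc(/C=C/C(=O)O)cc1OC(C)=O | intermediate
17 | (E)-3-(3,4-diacetoxyphenyl)prop-2-enoyl chloride | CC(=O)Oc1ccc(/C=C/C(=O)Cl)cc1OC(C)=O | intermediate
18 | methyl 1,3-bis-O-(3,4-di-O-acetylcaffeoyl)-4,5-anhydroquinate (bis-ester of 14) | O=C(/C=C/c1ccc(OC(C)=O)c(OC(C)=O)c1)O[C@@H]1C[C@@](OC(=O)/C=C/c2ccc(OC(C)=O)c(OC(C)=O)c2)(C(=O)OC)C[C@@H]2O[C@H]12 | intermediate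
19 | 1,3-bis-O-(3,4-di-O-acetylcaffeoyl)quinic acid 1,5-lactone, 4-OH free (not isolated) | O=C(/C=C/c1ccc(OC(C)=O)c(OC(C)=O)c1)O[C@@H]1C[C@]2(OC(=O)/C=C/c3ccc(OC(C)=O)c(OC(C)=O)c3)C[C@@H](OC2=O)[C@@H]1O | intermediate
20 | 1,3-di-O-caffeoylquinic acid, (1R,3R,4S,5R) | O=C(/C=C/c1ccc(O)c(O)c1)O[C@@H]1C[C@@](OC(=O)/C=C/c2ccc(O)c(O)c2)(C(=O)O)C[C@@H](O)[C@@H]1O | target

**Step count and risks**
Total steps: 12. Longest linear sequence: 10 (steps 1–8, 11, 12); steps 9–10 are a two-step branch to 17.

Step 12. The protonated oxirane may be opened by an external nucleophile (at C4, or at C5 without engaging the ester) before the ester carbonyl attacks, or the O-methyl lactonium ion may fail to lose its methyl group so that a methyl ester survives; long acid exposure may also let the C3 ester move to O4. Fallback: free the carboxyl under neutral conditions before the oxirane is activated. It sets out from 11: elimination as in step 7, but the carbonate is cleaved with K2CO3 in allyl alcohol, which should also exchange the methyl ester and give prop-2-en-1-yl (1R,3R)-1,3-dihydroxycyclohex-4-ene-1-carboxylate F1. VO(acac)2/t-BuOOH should give the allyl ester epoxy diol F2, and acylation with 17 the allyl ester bis(diacetylcaffeate) F3. Pd(PPh3)4/PhSiH3 should then remove the allyl group to give the epoxy acid F4 (not isolated), whose free carboxyl opens the oxirane at C5 with cat. CSA. The fallback comes back at 19, which is hydrolysed as in the second half of step 12.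

Step 6. The C1 ester carbonyl may compete for the iodonium ion (iodolactonization), IBr may simply add across the alkene, or the hindered Boc group may be lost. Fallback: install O3 and the C4=C5 alkene by epoxide transposition. It sets out from 8: hydroxyl-directed epoxidation (VO(acac)2, t-BuOOH) should give the cis-epoxy alcohol methyl 3-hydroxy-7-oxabicyclo[4.1.0]heptane-3-carboxylate F5. Trans-diaxial opening at C4 with PhSeNa (PhSeSePh, NaBH4, EtOH) should give the hydroxy selenide F6. H2O2 oxidation gives the selenoxide F7 (not isolated), whose syn-elimination away from the carbinol carbon comes back at 13.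

Step 11. Acylation of the hindered tertiary C1–OH by the bulky conjugated acid chloride may stall, chloride may open the oxirane, or acetyl groups may transfer from the aryl acetates. Fallback: build the caffeoyl C=C bonds on the scaffold. It sets out from 14: both hydroxyls are acylated with the small, more electrophilic (diethoxyphosphoryl)acetyl chloride (pyridine, CH2Cl2) to give the bis(phosphonoacetate) F8. A two-fold Horner–Wadsworth–Emmons olefination with 3,4-diacetoxybenzaldehyde (LiCl, DBU, MeCN) should then give the (E,E)-bis-ester and come back at 18.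

Further compounds
F1 | step 12 | prop-2-en-1-yl (1R,3R)-1,3-dihydroxycyclohex-4-ene-1-carboxylate | O[C@@H]1C[C@@](O)(C(=O)OCC=C)CC=C1
F2 | step 12 | allyl ester analogue of 14 (oxirane cis to both hydroxyls) | O[C@@H]1C[C@@](O)(C(=O)OCC=C)C[C@@H]2O[C@H]12
F3 | step 12 | allyl ester analogue of 18 | O=C(/C=C/c1ccc(OC(C)=O)c(OC(C)=O)c1)O[C@@H]1C[C@@](OC(=O)/C=C/c2ccc(OC(C)=O)c(OC(C)=O)c2)(C(=O)OCC=C)C[C@@H]2O[C@H]12
F4 | step 12 | 1,3-bis-O-(3,4-di-O-acetylcaffeoyl)-4,5-anhydroquinic acid (not isolated) | O=C(/C=C/c1ccc(OC(C)=O)c(OC(C)=O)c1)O[C@@H]1C[C@@](OC(=O)/C=C/c2ccc(OC(C)=O)c(OC(C)=O)c2)(C(=O)O)C[C@@H]2O[C@H]12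
F5 | step 6 | methyl 3-hydroxy-7-oxabicyclo[4.1.0]heptane-3-carboxylate, oxirane cis to OH | C1[C@@](O)(C(=O)OC)CC[C@@H]2O[C@H]12
F6 | step 6 | methyl 1,3-dihydroxy-4-(phenylselanyl)cyclohexane-1-carboxylate, 1,3-cis-diol, Se trans to C3–OH | O[C@@H]1C[C@@](O)(C(=O)OC)CC[C@H]1[Se]c1ccccc1
F7 | step 6 | selenoxide of F6 (not isolated) | O[C@@H]1C[C@@](O)(C(=O)OC)CC[C@H]1[Se](=O)c1ccccc1
F8 | step 11 | bis[(diethoxyphosphoryl)acetate] of 14 | CCOP(=O)(OCC)CC(=O)O[C@@H]1C[C@@](OC(=O)CP(=O)(OCC)OCC)(C(=O)OC)C[C@@H]2O[C@H]12
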